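**Retrosynthetic overview**

- The target is ring A (2,4-dibromo-6-methoxyphenoxy) joined through oxygen to C2' of ring B, a phenol with OH at C1' and Br at C4' and C6'. No ring is formed in the route; both benzene rings are bought.
- The strategy rests on one feature of ring B: the neighbouring heteroatom carbons C1' (OH) and C2' (O-aryl) lie beside the C6' bromine. They are read as the two ends of a C1'≡C2' aryne that this bromine polarises.
- C1'–OH is traced back to C1'–I (iodine–magnesium exchange, borylation, oxidation). C2'–O and C1'–I are formed together from 3,5-dibromobenzyne, a caesium aryloxide and C6F5I.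
- The aryne precursor comes from 2,4,6-tribromophenol (O-silylation, Br/Li exchange, retro-Brook shift, triflation). The aryloxide comes from 2-bromo-6-methoxyphenol (para bromination, salt formation).
- Order: ring B precursor (steps 1–2), ring A nucleophile (steps 3–4), three-component union (step 5), oxygenation at C1' (step 6).

Key step: step 5

Assumption: 2-bromo-6-methoxyphenol is used for ring A in place of guaiacol, because a second bromination of 4-bromoguaiacol can go para to the methoxy group; with the ortho bromine already in place, only the position para to OH remains to be brominated.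

**Route**

Step 1
Reactants: 1 2,4,6-tribromophenol
Product: 2 trimethyl(2,4,6-tribromophenoxy)silane
Conditions: HMDS (0.7 equiv), THF, reflux; volatiles removed in vacuo, used crude
Reagents that add atoms: hexamethyldisilazane, C[Si](C)(C)N[Si](C)(C)C
Why: O-Silylation of the acidic phenol with HMDS (silyl ether formation) is driven by loss of ammonia and leaves the three C–Br bonds untouched.

Step 2
Reactants: 2 trimethyl(2,4,6-tribromophenoxy)silane
Product: 5 2,4-dibromo-6-(trimethylsilyl)phenyl trifluoromethanesulfonate, via aryllithium 3 (not isolated), via lithium phenoxide 4 (not isolated)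
Conditions: n-BuLi (1.05 equiv), THF, −100 → −78 °C; Tf2O (1.2 equiv), −100 → −78 °C; cold aq. NaHCO3
Reagents that add atoms: n-butyllithium, CCCC[Li]; trifluoromethanesulfonic anhydride, O=S(=O)(OS(=O)(=O)C(F)(F)F)C(F)(F)F
Why: Bromine–lithium exchange takes place at one of the two equivalent bromines ortho to the silyloxy group (inductive stabilisation and O–Li contact favour it over the para bromine), the ortho-lithio silyl ether undergoes the anionic 1,3 O→C silyl shift (retro-Brook rearrangement), and the lithium phenoxide is O-triflated, the standard one-flask access to ortho-silylaryl triflates.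

Step 3
Reactants: 6 2-bromo-6-methoxyphenol
Product: 7 2,4-dibromo-6-methoxyphenol
Conditions: NBS (1.05 equiv), MeCN, 0 °C → rt
Reagents that add atoms: N-bromosuccinimide, O=C1CCC(=O)N1Br
Why: Electrophilic aromatic bromination goes to C4, para to the free hydroxyl and the most activated open position of a 2,6-disubstituted phenol, with NBS as a mild source of electrophilic bromine.

Step 4
Reactants: 7 2,4-dibromo-6-methoxyphenol
Product: 8 caesium 2,4-dibromo-6-methoxyphenolate
Conditions: CsOH·H2O (1.0 equiv), MeOH, rt; evaporate; PhMe azeotrope; 80 °C, high vacuum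
Reagents that add atoms: caesium hydroxide monohydrate, O.[OH-].[Cs+]
Why: Simple acid–base salt formation, after which azeotropic and vacuum drying removes water and methanol so that the aryloxide enters the aryne step free of any proton source.

Step 5
Reactants: 5 2,4-dibromo-6-(trimethylsilyl)phenyl trifluoromethanesulfonate; 8 caesium 2,4-dibromo-6-methoxyphenolate; 9 iodopentafluorobenzene
Product: 12 1,5-dibromo-3-(2,4-dibromo-6-methoxyphenoxy)-2-iodobenzene, via 3,5-dibromobenzyne 10 (not isolated), via aryl caesium 11 (not isolated)
Conditions: 8 (1.5 equiv), 9 (3 equiv), CsF (3 equiv), 18-crown-6 (3 equiv), THF, 0 °C → rt, 5 added slowly by syringe pump; then H2O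
Reagents that add atoms: none
Why: Proposed new method: fluoride from CsF/18-crown-6 attacks the silicon of 5 and triflate leaves to give 3,5-dibromobenzyne 10 (formal triple bond C1'–C2'), the dried caesium aryloxide 8 adds through oxygen at C2', and the C1' aryl anion 11 is iodinated by halophilic attack on 9, which releases the more stable pentafluorophenyl anion. The closest known reaction types are the fluoride-induced O-arylation of phenols with ortho-silylaryl triflates and three-component aryne couplings in which the aryl anion is quenched by halogen transfer from a polyhalogenated donor; combining an aryloxide with an aryl iodide donor in this way is new. No ring is closed and no stereocentre is formed. The step needs O–C2' and not O–C1' bond formation: the C6' bromine widens the aryne angle at C2' and stabilises negative charge at C1' inductively (distortion model for 3-halobenzynes), which should outweigh the weak opposite bias of the C4' bromine (meta to C2'), and the bulk of the 2,6-disubstituted aryloxide also favours the remote C2'. Because every ortho and para carbon of 8 carries Br or OMe, the ambident aryloxide can react only at oxygen. Bromide loss from 11 (a second aryne) and protonation are held back by the threefold excess of 9, the proton-free medium (preformed salt, THF in place of MeCN) and slow addition of 5 at low temperature.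

Step 6
Reactants: 12 1,5-dibromo-3-(2,4-dibromo-6-methoxyphenoxy)-2-iodobenzene
Product: 15 2,4-dibromo-6-(2,4-dibromo-6-methoxyphenoxy)phenol, via aryl Grignard 13 (not isolated), via dimethyl boronate 14 (not isolated)
Conditions: iPrMgCl·LiCl (1.05 equiv), THF, −78 → −40 °C; B(OMe)3 (2 equiv), −78 → 0 °C; AcOH, 30% aq. H2O2, 0 °C → rt; aq. Na2S2O3
Reagents that add atoms: isopropylmagnesium chloride–lithium chloride, CC(C)[Mg]Cl.[Li+].[Cl-]; trimethyl borate, COB(OC)OC; hydrogen peroxide, OO
Why: Iodine–magnesium exchange with the turbo-Grignard reagent is much faster at the C1'–I bond, activated by the flanking Br and O-aryl groups, than at any C–Br bond and the ortho-bromoaryl Grignard is stable below −40 °C; borylation with trimethyl borate and the peroxide-induced 1,2-aryl shift from boron to oxygen (boronate oxidation) then put OH exactly where the iodine was.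

**Compound list**

1 | 2,4,6-tribromophenol | Oc1c(Br)cc(Br)cc1Br | starting material
2 | trimethyl(2,4,6-tribromophenoxy)silane | C[Si](C)(C)Oc1c(Br)cc(Br)cc1Br | intermediate
3 | [3,5-dibromo-2-(trimethylsilyloxy)phenyl]lithium | C[Si](C)(C)Oc1c(Br)cc(Br)cc1[Li] | intermediate
4 | lithium 2,4-dibromo-6-(trimethylsilyl)phenolate | C[Si](C)(C)c1cc(Br)cc(Br)c1[O-].[Li+] | intermediate
5 | 2,4-dibromo-6-(trimethylsilyl)phenyl trifluoromethanesulfonate | C[Si](C)(C)c1cc(Br)cc(Br)c1OS(=O)(=O)C(F)(F)F | intermediate
6 | 2-bromo-6-methoxyphenol | COc1cccc(Br)c1O | starting material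
7 | 2,4-dibromo-6-methoxyphenol | COc1cc(Br)cc(Br)c1O | intermediate
8 | caesium 2,4-dibromo-6-methoxyphenolate | COc1cc(Br)cc(Br)c1[O-].[Cs+] | intermediate
9 | iodopentafluorobenzene | Fc1c(F)c(F)c(I)c(F)c1F | starting material
10 | 3,5-dibromobenzyne (1,2-didehydro-3,5-dibromobenzene, aryne bond C1'≡C2') | BrC1=CC(Br)=CC#C1 | intermediate
11 | caesium 2,4-dibromo-6-(2,4-dibromo-6-methoxyphenoxy)phenide (carbanion at C1') | COc1cc(Br)cc(Br)c1Oc1cc(Br)cc(Br)[c-]1.[Cs+] | intermediate
12 | 1,5-dibromo-3-(2,4-dibromo-6-methoxyphenoxy)-2-iodobenzene | COc1cc(Br)cc(Br)c1Oc1cc(Br)cc(Br)c1I | intermediate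
13 | [2,4-dibromo-6-(2,4-dibromo-6-methoxyphenoxy)phenyl]magnesium chloride | COc1cc(Br)cc(Br)c1Oc1cc(Br)cc(Br)c1[Mg]Cl | intermediate
14 | dimethyl [2,4-dibromo-6-(2,4-dibromo-6-methoxyphenoxy)phenyl]boronate | COB(OC)c1c(Br)cc(Br)cc1Oc1c(OC)cc(Br)cc1Br | intermediate
15 | 2,4-dibromo-6-(2,4-dibromo-6-methoxyphenoxy)phenol | COc1cc(Br)cc(Br)c1Oc1cc(Br)cc(Br)c1O | target

**Step count**

Total: 6 steps. Longest linear sequence: 4 steps (steps 1, 2, 5, 6, or equally steps 3, 4, 5, 6).

**Steps most likely to fail**

Step 5 (Proposed new method). Several processes could divert it: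
- the C1' anion may lose the C6' bromide, or pick up a proton, before iodine transfer;
- the aryloxide may add with the reverse orientation;
- the aryloxide may be consumed by aromatic substitution on the perfluoroarene, or by fluoride loss from the pentafluorophenyl anion to give tetrafluorobenzyne.

The fallback uses known chemistry, sets out from phenol 7 and comes back at target 15. It replaces steps 5 and 6 and needs neither 5 nor 9. Nucleophilic aromatic substitution of commercial 2,4-dibromo-6-fluorobenzaldehyde (O=Cc1c(F)cc(Br)cc1Br) by 7 (K2CO3, DMF, 80 °C) should give 2,4-dibromo-6-(2,4-dibromo-6-methoxyphenoxy)benzaldehyde F1. Baeyer–Villiger oxidation (mCPBA, CH2Cl2, rt) should then give 2,4-dibromo-6-(2,4-dibromo-6-methoxyphenoxy)phenyl formate F2. NaOH in MeOH/H2O followed by HCl should cleave F2 to 15.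

Step 6. The risks are competing bromine–magnesium exchange, loss of magnesium halide from the ortho-bromo Grignard to form an aryne, slow borylation between two ortho substituents, and protodeboronation before the oxidation. The fallback sets out from 12 through Grignard 13, generated as in step 6, and comes back at 15 without any boron intermediate. Trapping 13 with tert-butyl peroxybenzoate (CC(C)(C)OOC(=O)c1ccccc1; THF, −78 → 0 °C) should form the C–O bond directly and give 1,5-dibromo-2-tert-butoxy-3-(2,4-dibromo-6-methoxyphenoxy)benzene F3. TFA in CH2Cl2 at 0 °C should then remove the tert-butyl group to give 15.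

Step 2. The risks are exchange at the para bromine or twofold exchange, an incomplete O→C silyl shift, and loss of silicon on work-up. The fallback makes iodine the exchange handle. It does not set out from a numbered compound: it replaces 1 by commercial 2,4-dibromophenol (Oc1ccc(Br)cc1Br) and comes back at aryllithium 3, from which step 2 continues unchanged to 5. Ortho iodination (NIS, cat. TsOH, MeCN) should give 2,4-dibromo-6-iodophenol F4. HMDS should convert F4 to (2,4-dibromo-6-iodophenoxy)trimethylsilane F5. With n-BuLi at −100 °C, F5 should exchange only at iodine to give 3.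

**Further compounds**

F1 | step 5 | 2,4-dibromo-6-(2,4-dibromo-6-methoxyphenoxy)benzaldehyde | O=Cc1c(Br)cc(Br)cc1Oc1c(OC)cc(Br)cc1Br
F2 | step 5 | 2,4-dibromo-6-(2,4-dibromo-6-methoxyphenoxy)phenyl formate | O=COc1c(Br)cc(Br)cc1Oc1c(OC)cc(Br)cc1Br
F3 | step 6 | 1,5-dibromo-2-tert-butoxy-3-(2,4-dibromo-6-methoxyphenoxy)benzene | COc1cc(Br)cc(Br)c1Oc1cc(Br)cc(Br)c1OC(C)(C)C
F4 | step 2 | 2,4-dibromo-6-iodophenol | Oc1c(I)cc(Br)cc1Br
F5 | step 2 | (2,4-dibromo-6-iodophenoxy)trimethylsilane | C[Si](C)(C)Oc1c(I)cc(Br)cc1Br
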